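**Retrosynthetic overview**
1. Target 23 comes from the benzyl-protected acid 22 by one hydrogenation that saturates C4=C5 and frees both phenols. The CO2H is put on last (formylation, then oxidation of diacetate 19), so no hydroxy ester that could lactonise to a dihydroisocoumarin ever exists.
2. Diacetate 19 comes from a Z-Wittig union at C4=C5 of aldehyde 10 (arene plus C1–C4) and phosphonium salt 15 (C5–C13).
3. Aldehyde 10 comes from β-keto ester 7 by Ru–BINAP asymmetric hydrogenation (sets C2); 7 comes from arylacetic acid 3 and a malonate half-ester.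
4. Salt 15 comes from 9-bromononan-2-one 12 by ketoreductase reduction (sets C12); 12 comes from Wacker oxidation of 9-bromonon-1-ene.
5. No ring is formed: the benzene ring, the only ring, comes intact from methyl 3,5-dihydroxyphenylacetate.

Assumption: the SMILES is read as 2-[(2S,12R)-2,12-diacetoxytridecyl]-4,6-dihydroxybenzoic acid, and compounds 1, 4 and 11 are taken as purchasable.

**Step 1**
Reactants: 1 methyl 2-(3,5-dihydroxyphenyl)acetate
Product: 2 methyl 2-[3,5-bis(benzyloxy)phenyl]acetate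
Conditions: BnBr (2.3 equiv), K2CO3 (3 equiv), acetone, reflux
Reagents that add atoms: benzyl bromide, BrCc1ccccc1
Why: Williamson ether synthesis, in which K2CO3 deprotonates only the phenols and the ester α-CH2 is left alone.

**Step 2**
Reactants: 2 methyl 2-[3,5-bis(benzyloxy)phenyl]acetate
Product: 3 2-[3,5-bis(benzyloxy)phenyl]acetic acid
Conditions: LiOH·H2O (3 equiv), THF/MeOH/H2O, rt; then 1 M HCl
Reagents that add atoms: lithium hydroxide, [Li+].[OH-]
Why: Ester saponification of an unhindered methyl ester, with benzyl ethers inert to aqueous base.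

**Step 3**
Reactants: 3 2-[3,5-bis(benzyloxy)phenyl]acetic acid; 4 potassium monomethyl malonate
Product: 7 methyl 4-[3,5-bis(benzyloxy)phenyl]-3-oxobutanoate, via acyl imidazolide 5 (not isolated), via acylmalonate half-ester 6 (not isolated)
Conditions: 1,1'-carbonyldiimidazole (1.1 equiv), THF, rt; then 4 (1.5 equiv), MgCl2 (1.5 equiv), Et3N, MeCN/THF, rt to 40 °C; 1 M HCl work-up
Reagents that add atoms: none
Why: Masamune–Brooks homologation, in which the magnesium malonate enolate is C-acylated by the imidazolide and the resulting β-keto acid loses CO2 on acidification.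

**Step 4**
Reactants: 7 methyl 4-[3,5-bis(benzyloxy)phenyl]-3-oxobutanoate
Product: 8 methyl (3R)-4-[3,5-bis(benzyloxy)phenyl]-3-hydroxybutanoate
Conditions: [RuCl(p-cymene)((R)-BINAP)]Cl (1 mol %), H2 (10 bar), MeOH, 60 °C
Reagents that add atoms: none
Why: Noyori asymmetric hydrogenation of a β-keto ester, where ester chelation to the (R)-BINAP–Ru hydride fixes the face of hydride delivery and gives the (3R) alcohol (as for simple 3-oxobutanoates), while the homogeneous Ru catalyst leaves benzyl ethers untouched.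

**Step 5**
Reactants: 8 methyl (3R)-4-[3,5-bis(benzyloxy)phenyl]-3-hydroxybutanoate
Product: 9 methyl (3R)-4-[3,5-bis(benzyloxy)phenyl]-3-[(tert-butyldimethylsilyl)oxy]butanoate
Conditions: TBSCl (1.3 equiv), imidazole (2.5 equiv), DMF, rt
Reagents that add atoms: tert-butyldimethylsilyl chloride, CC(C)(C)[Si](C)(C)Cl
Why: Imidazole-promoted silylation of a secondary alcohol, which does not touch the stereocentre and blocks β-elimination in the later steps.

**Step 6**
Reactants: 9 methyl (3R)-4-[3,5-bis(benzyloxy)phenyl]-3-[(tert-butyldimethylsilyl)oxy]butanoate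
Product: 10 (3R)-4-[3,5-bis(benzyloxy)phenyl]-3-[(tert-butyldimethylsilyl)oxy]butanal
Conditions: i-Bu2AlH (1.1 equiv), CH2Cl2, −78 °C; MeOH quench at −78 °C, aq. potassium sodium tartrate (KNaC4H4O6)
Reagents that add atoms: none
Why: Partial hydride reduction of an ester, in which the aluminium hemiacetal is stable at −78 °C (helped by the β-silyloxy oxygen) and releases the aldehyde only on work-up.

**Step 7**
Reactants: 11 9-bromonon-1-ene
Product: 12 9-bromononan-2-one
Conditions: PdCl2 (10 mol %), CuCl (1 equiv), O2 (1 atm), DMF/H2O 7:1, rt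
Reagents that add atoms: water, O
Why: Tsuji–Wacker oxidation, in which Markovnikov hydroxypalladation of the terminal alkene gives the methyl ketone and the remote primary bromide is unaffected.

**Step 8**
Reactants: 12 9-bromononan-2-one
Product: 13 (2R)-9-bromononan-2-ol
Conditions: ketoreductase ((R)-selective NADPH-dependent alcohol dehydrogenase of the Lactobacillus kefir type), NADP+ (cat.), i-PrOH (15 % v/v), MgCl2 (1 mM), K2HPO4/KH2PO4 buffer pH 7.0, 30 °C
Reagents that add atoms: none
Why: Enzymatic asymmetric ketone reduction, in which the anti-Prelog ketoreductase delivers hydride from NADPH to the si face of the methyl ketone to give the (R)-carbinol in very high ee, with isopropanol recycling the cofactor.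

**Step 9**
Reactants: 13 (2R)-9-bromononan-2-ol
Product: 14 {[(2R)-9-bromononan-2-yl]oxy}(tert-butyl)dimethylsilane
Conditions: TBSCl (1.2 equiv), imidazole (2 equiv), CH2Cl2, 0 °C to rt
Reagents that add atoms: tert-butyldimethylsilyl chloride, CC(C)(C)[Si](C)(C)Cl
Why: Silylation of the secondary alcohol with retention, run in CH2Cl2 so that imidazole does not alkylate on the primary bromide.

**Step 10**
Reactants: 14 {[(2R)-9-bromononan-2-yl]oxy}(tert-butyl)dimethylsilane
Product: 15 [(8R)-8-[(tert-butyldimethylsilyl)oxy]nonyl]triphenylphosphonium bromide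
Conditions: PPh3 (1.2 equiv), MeCN, 85 °C, 48 h
Reagents that add atoms: triphenylphosphine, c1ccc(cc1)P(c1ccccc1)c1ccccc1
Why: SN2 quaternisation of triphenylphosphine by an unhindered primary bromide, to which the secondary silyl ether is inert.

**Step 11**
Reactants: 15 [(8R)-8-[(tert-butyldimethylsilyl)oxy]nonyl]triphenylphosphonium bromide; 10 (3R)-4-[3,5-bis(benzyloxy)phenyl]-3-[(tert-butyldimethylsilyl)oxy]butanal
Product: 17 (2S,12R,4Z)-1-[3,5-bis(benzyloxy)phenyl]-2,12-bis[(tert-butyldimethylsilyl)oxy]tridec-4-ene, via phosphonium ylide 16 (not isolated)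
Conditions: 15 (1.3 equiv), NaN(SiMe3)2 (1.25 equiv), THF, −78 to 0 °C; then 10, −78 °C to rt
Reagents that add atoms: none
Why: Wittig olefination with a non-stabilised ylide under lithium-free conditions joins C4 to C5 as the Z-alkene without touching either stereocentre, and the alkene geometry is irrelevant because step 16 saturates it.

**Step 12**
Reactants: 17 (2S,12R,4Z)-1-[3,5-bis(benzyloxy)phenyl]-2,12-bis[(tert-butyldimethylsilyl)oxy]tridec-4-ene
Product: 18 (2S,12R,4Z)-1-[3,5-bis(benzyloxy)phenyl]tridec-4-ene-2,12-diol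
Conditions: Bu4NF (3 equiv), THF, rt to 40 °C
Reagents that add atoms: none
Why: Fluoride-mediated desilylation driven by the strong Si–F bond removes both silyl ethers at once with retention at both carbinol carbons.

**Step 13**
Reactants: 18 (2S,12R,4Z)-1-[3,5-bis(benzyloxy)phenyl]tridec-4-ene-2,12-diol
Product: 19 (2S,12R,4Z)-1-[3,5-bis(benzyloxy)phenyl]tridec-4-ene-2,12-diyl diacetate
Conditions: Ac2O (4 equiv), pyridine, DMAP (cat.), CH2Cl2, 0 °C to rt
Reagents that add atoms: acetic anhydride, CC(=O)OC(C)=O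
Why: DMAP-catalysed acylation of both secondary alcohols at oxygen, so both configurations are retained.

**Step 14**
Reactants: 19 (2S,12R,4Z)-1-[3,5-bis(benzyloxy)phenyl]tridec-4-ene-2,12-diyl diacetate
Product: 21 2,4-bis(benzyloxy)-6-[(2S,12R,4Z)-2,12-diacetoxytridec-4-en-1-yl]benzaldehyde, via aryl iminium chloride 20 (not isolated)
Conditions: POCl3 (2 equiv), DMF, 0 to 50 °C; then aq. NaOAc, rt
Reagents that add atoms: N,N-dimethylformamide, CN(C)C=O; water, O
Why: Vilsmeier–Haack formylation of the electron-rich resorcinol diether goes to the ring carbon next to the side chain (para to one benzyloxy, ortho to the other) rather than the more crowded carbon between the two benzyloxy groups, and acetates, benzyl ethers and the isolated alkene tolerate the reagent.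

**Step 15**
Reactants: 21 2,4-bis(benzyloxy)-6-[(2S,12R,4Z)-2,12-diacetoxytridec-4-en-1-yl]benzaldehyde
Product: 22 2,4-bis(benzyloxy)-6-[(2S,12R,4Z)-2,12-diacetoxytridec-4-en-1-yl]benzoic acid
Conditions: NaClO2 (3 equiv), NaH2PO4 (3 equiv), 2-methyl-2-butene (20 equiv), t-BuOH/THF/H2O, 0 °C to rt
Reagents that add atoms: sodium chlorite, [Na+].[O-]Cl=O
Why: Pinnick oxidation converts the aldehyde to the acid at about pH 4, where the acetates survive, and the excess trisubstituted alkene traps HOCl before it can attack the ring or the chain alkene.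

**Step 16**
Reactants: 22 2,4-bis(benzyloxy)-6-[(2S,12R,4Z)-2,12-diacetoxytridec-4-en-1-yl]benzoic acid
Product: 23 2-[(2S,12R)-2,12-diacetoxytridecyl]-4,6-dihydroxybenzoic acid
Conditions: H2 (1 atm), 10 % Pd on carbon, EtOAc, rt
Reagents that add atoms: none
Why: Heterogeneous catalytic hydrogenation saturates the alkene and hydrogenolyses both aryl benzyl ethers under neutral conditions, which leave the homobenzylic and alkyl acetates and the free acid intact.

**Compound list**
1 | methyl 2-(3,5-dihydroxyphenyl)acetate | COC(=O)Cc1cc(O)cc(O)c1 | starting material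
2 | methyl 2-[3,5-bis(benzyloxy)phenyl]acetate | COC(=O)Cc1cc(OCc2ccccc2)cc(OCc2ccccc2)c1 | intermediate
3 | 2-[3,5-bis(benzyloxy)phenyl]acetic acid | OC(=O)Cc1cc(OCc2ccccc2)cc(OCc2ccccc2)c1 | intermediate
4 | potassium monomethyl malonate (potassium 3-methoxy-3-oxopropanoate) | COC(=O)CC(=O)[O-].[K+] | starting material
5 | 2-[3,5-bis(benzyloxy)phenyl]-1-(1H-imidazol-1-yl)ethan-1-one (acyl imidazolide) | O=C(Cc1cc(OCc2ccccc2)cc(OCc2ccccc2)c1)n1ccnc1 | intermediate
6 | 2-{[3,5-bis(benzyloxy)phenyl]acetyl}-3-methoxy-3-oxopropanoic acid (acylmalonate half-ester, present as its magnesium chelate) | COC(=O)C(C(=O)O)C(=O)Cc1cc(OCc2ccccc2)cc(OCc2ccccc2)c1 | intermediate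
7 | methyl 4-[3,5-bis(benzyloxy)phenyl]-3-oxobutanoate | COC(=O)CC(=O)Cc1cc(OCc2ccccc2)cc(OCc2ccccc2)c1 | intermediate
8 | methyl (3R)-4-[3,5-bis(benzyloxy)phenyl]-3-hydroxybutanoate | COC(=O)C[C@H](O)Cc1cc(OCc2ccccc2)cc(OCc2ccccc2)c1 | intermediate
9 | methyl (3R)-4-[3,5-bis(benzyloxy)phenyl]-3-[(tert-butyldimethylsilyl)oxy]butanoate | COC(=O)C[C@H](O[Si](C)(C)C(C)(C)C)Cc1cc(OCc2ccccc2)cc(OCc2ccccc2)c1 | intermediate
10 | (3R)-4-[3,5-bis(benzyloxy)phenyl]-3-[(tert-butyldimethylsilyl)oxy]butanal | O=CC[C@H](O[Si](C)(C)C(C)(C)C)Cc1cc(OCc2ccccc2)cc(OCc2ccccc2)c1 | intermediate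
11 | 9-bromonon-1-ene | C=CCCCCCCCBr | starting material
12 | 9-bromononan-2-one | CC(=O)CCCCCCCBr | intermediate
13 | (2R)-9-bromononan-2-ol | C[C@@H](O)CCCCCCCBr | intermediate
14 | {[(2R)-9-bromononan-2-yl]oxy}(tert-butyl)dimethylsilane | C[C@@H](O[Si](C)(C)C(C)(C)C)CCCCCCCBr | intermediate
15 | [(8R)-8-[(tert-butyldimethylsilyl)oxy]nonyl]triphenylphosphonium bromide | C[C@@H](O[Si](C)(C)C(C)(C)C)CCCCCCC[P+](c1ccccc1)(c1ccccc1)c1ccccc1.[Br-] | intermediate
16 | [(8R)-8-[(tert-butyldimethylsilyl)oxy]nonylidene]triphenylphosphorane (ylide) | C[C@@H](O[Si](C)(C)C(C)(C)C)CCCCCCC=P(c1ccccc1)(c1ccccc1)c1ccccc1 | intermediate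
17 | (2S,12R,4Z)-1-[3,5-bis(benzyloxy)phenyl]-2,12-bis[(tert-butyldimethylsilyl)oxy]tridec-4-ene | CC(C)(C)[Si](C)(C)O[C@@H](C/C=C\CCCCCC[C@@H](C)O[Si](C)(C)C(C)(C)C)Cc1cc(OCc2ccccc2)cc(OCc2ccccc2)c1 | intermediate
18 | (2S,12R,4Z)-1-[3,5-bis(benzyloxy)phenyl]tridec-4-ene-2,12-diol | O[C@@H](C/C=C\CCCCCC[C@@H](C)O)Cc1cc(OCc2ccccc2)cc(OCc2ccccc2)c1 | intermediate
19 | (2S,12R,4Z)-1-[3,5-bis(benzyloxy)phenyl]tridec-4-ene-2,12-diyl diacetate | CC(=O)O[C@@H](C/C=C\CCCCCC[C@@H](C)OC(C)=O)Cc1cc(OCc2ccccc2)cc(OCc2ccccc2)c1 | intermediate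
20 | {2,4-bis(benzyloxy)-6-[(2S,12R,4Z)-2,12-diacetoxytridec-4-en-1-yl]benzylidene}dimethylammonium chloride | CC(=O)O[C@@H](C/C=C\CCCCCC[C@@H](C)OC(C)=O)Cc1cc(OCc2ccccc2)cc(OCc2ccccc2)c1C=[N+](C)C.[Cl-] | intermediate
21 | 2,4-bis(benzyloxy)-6-[(2S,12R,4Z)-2,12-diacetoxytridec-4-en-1-yl]benzaldehyde | CC(=O)O[C@@H](C/C=C\CCCCCC[C@@H](C)OC(C)=O)Cc1cc(OCc2ccccc2)cc(OCc2ccccc2)c1C=O | intermediate
22 | 2,4-bis(benzyloxy)-6-[(2S,12R,4Z)-2,12-diacetoxytridec-4-en-1-yl]benzoic acid | CC(=O)O[C@@H](C/C=C\CCCCCC[C@@H](C)OC(C)=O)Cc1cc(OCc2ccccc2)cc(OCc2ccccc2)c1C(=O)O | intermediate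
23 | 2-[(2S,12R)-2,12-diacetoxytridecyl]-4,6-dihydroxybenzoic acid | CC(=O)O[C@@H](CCCCCCCCC[C@@H](C)OC(C)=O)Cc1cc(O)cc(O)c1C(=O)O | target

**Totals**
Total step count: 16. Longest linear sequence: 12 steps (steps 1–6, then 11–16); the side branch is steps 7–10.

**Three steps most likely to fail, with fallbacks**

Step 14 (Vilsmeier–Haack formylation; risk of sluggish reaction at the flanked ring carbon or some attack between the two benzyloxy groups). The fallback sets out from 19 and comes back to the route at 23. Brominate 19 with N-bromosuccinimide in MeCN at 0 °C, which goes cleanly para to a benzyloxy group and next to the chain, to give (2S,12R,4Z)-1-[3,5-bis(benzyloxy)-2-bromophenyl]tridec-4-ene-2,12-diyl diacetate F1. Carbonylate this with Pd(OAc)2/Xantphos, CO (5 bar, so that CO insertion stays ahead of any cyclisation onto the chain alkene), benzyl alcohol and Et3N in toluene at 100 °C to give benzyl 2,4-bis(benzyloxy)-6-[(2S,12R,4Z)-2,12-diacetoxytridec-4-en-1-yl]benzoate F2. Hydrogenation over Pd on carbon under the conditions of step 16 then removes all three benzyl groups and the alkene and gives 23, bypassing steps 14 and 15.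

Step 6 (partial reduction; risk of over-reduction to the alcohol or incomplete conversion). The fallback sets out from 9 and comes back at 10. Reduce 9 fully with LiBH4 in THF (0 °C to rt) to (3R)-4-[3,5-bis(benzyloxy)phenyl]-3-[(tert-butyldimethylsilyl)oxy]butan-1-ol F3, then oxidise with Dess–Martin periodinane/NaHCO3 in CH2Cl2 to aldehyde 10.

Step 8 (ketoreductase reduction; risk of low activity on a water-insoluble bromo ketone). The fallback sets out from 12 and comes back at 13. Reduce 12 with NaBH4 in MeOH at 0 °C to racemic 9-bromononan-2-ol F4. Resolve it by lipase-catalysed acyl transfer (immobilised Candida antarctica lipase B, vinyl acetate, MTBE, 30 °C, stopped near 50 % conversion), which acetylates only the (R)-alcohol to give (2R)-9-bromononan-2-yl acetate F5. The unreacted (2S)-9-bromononan-2-ol F6 is separated on silica and can be oxidised back to 12 for recycling. Methanolysis of F5 (K2CO3, MeOH, 0 °C) gives 13.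

**Further compounds**
F1 | step 14 | (2S,12R,4Z)-1-[3,5-bis(benzyloxy)-2-bromophenyl]tridec-4-ene-2,12-diyl diacetate | CC(=O)O[C@@H](C/C=C\CCCCCC[C@@H](C)OC(C)=O)Cc1cc(OCc2ccccc2)cc(OCc2ccccc2)c1Br
F2 | step 14 | benzyl 2,4-bis(benzyloxy)-6-[(2S,12R,4Z)-2,12-diacetoxytridec-4-en-1-yl]benzoate | CC(=O)O[C@@H](C/C=C\CCCCCC[C@@H](C)OC(C)=O)Cc1cc(OCc2ccccc2)cc(OCc2ccccc2)c1C(=O)OCc1ccccc1
F3 | step 6 | (3R)-4-[3,5-bis(benzyloxy)phenyl]-3-[(tert-butyldimethylsilyl)oxy]butan-1-ol | OCC[C@H](O[Si](C)(C)C(C)(C)C)Cc1cc(OCc2ccccc2)cc(OCc2ccccc2)c1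
F4 | step 8 | racemic 9-bromononan-2-ol | CC(O)CCCCCCCBr
F5 | step 8 | (2R)-9-bromononan-2-yl acetate | C[C@@H](OC(C)=O)CCCCCCCBr
F6 | step 8 | (2S)-9-bromononan-2-ol | C[C@H](O)CCCCCCCBr
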